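**Strategy**

The oxolane (O1, C2 aryl, C3, C4, C5) is traced back to (5S)-5-(d-menthyloxy)-2(5H)-furanone, whose carbonyl, α-, β- and acetal carbons are C5, C4, C3 and the hydroxymethyl carbon C9. The key step exploits this C5–C4–C3–C9 array: lithiated 2-(3,4,5-trimethoxyphenyl)-1,3-dithiane (C2 as acyl anion) adds to C3 anti to the menthyloxy group and the enolate is benzylated at C4 by 3-benzyloxy-4,5-dimethoxybenzyl bromide (benzylic carbon C7'), forming C2–C3, C4–C7' and both stereocentres in one flask. Dithiane hydrolysis, LiAlH4 reduction, acid-mediated O1–C2 closure (aryl trans to C9) and hydrogenolysis finish the 2,3-trans-3,4-cis target.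

Key step: step 7

Remark: the target is (2R,3S,4S), i.e. 2,3-trans and 3,4-cis, which requires the (+)-menthol-derived (5S) butenolide. The carbinol carbon of the triol is carried as both epimers because the ring closure passes through the benzylic cation.

**Route**

Step 1
Reactants: 1 furfural
Product: 3 5-hydroxy-2(5H)-furanone (racemic), via furfural endoperoxide 2 (not isolated)
Conditions: O2, rose bengal (cat.), hν (visible), MeOH, rt
Reagents that add atoms: dioxygen, O=O
Why: Sensitised singlet oxygen adds [4+2] across the furan diene to give endoperoxide 2, which methanol cleaves at the formyl group (loss of methyl formate) to the hydroxybutenolide, a standard furan photo-oxygenation; the hemiacetal centre is racemic and is fixed in step 2.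

Step 2
Reactants: 3 5-hydroxy-2(5H)-furanone, 4 (+)-menthol
Product: 6 (5S)-5-[(1S,2R,5S)-menthyloxy]-2(5H)-furanone, via (5R) epimer 5 (not isolated)
Conditions: CSA (cat.), toluene, reflux, Dean–Stark; crystallise from hexane, −20 °C; mother liquor re-equilibrated with CSA and recrystallised
Reagents that add atoms: none
Why: Acid-catalysed acetalisation through the cyclic oxocarbenium ion gives both C5 epimers, which interconvert under the acid, and the (5S) epimer (mirror image of the well-crystallising l-menthyl compound) should be removed by crystallisation, so the acetal stereocentre is set by crystallisation-driven epimerisation.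

Step 3
Reactants: 7 3,4,5-trimethoxybenzaldehyde
Product: 8 2-(3,4,5-trimethoxyphenyl)-1,3-dithiane
Conditions: HS(CH2)3SH, BF3·OEt2 (cat.), CH2Cl2, 0 °C → rt
Reagents that add atoms: propane-1,3-dithiol, SCCCS
Why: Lewis-acid-catalysed thioacetalisation of an aromatic aldehyde, driven by formation of the six-membered dithiane.

Step 4
Reactants: 9 3-hydroxy-4,5-dimethoxybenzaldehyde
Product: 10 3-benzyloxy-4,5-dimethoxybenzaldehyde
Conditions: BnBr, K2CO3, DMF, rt
Reagents that add atoms: benzyl bromide, BrCc1ccccc1
Why: Williamson etherification of the phenoxide, the only acidic site, with benzyl bromide; the aldehyde is inert to carbonate.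

Step 5
Reactants: 10 3-benzyloxy-4,5-dimethoxybenzaldehyde
Product: 11 (3-benzyloxy-4,5-dimethoxyphenyl)methanol
Conditions: NaBH4, MeOH, 0 °C
Reagents that add atoms: none
Why: Borohydride reduction of an aromatic aldehyde to the benzylic alcohol, leaving the aryl ethers untouched.

Step 6
Reactants: 11 (3-benzyloxy-4,5-dimethoxyphenyl)methanol
Product: 12 3-benzyloxy-4,5-dimethoxybenzyl bromide
Conditions: PBr3, CH2Cl2, 0 °C; used promptly
Reagents that add atoms: phosphorus tribromide, BrP(Br)Br
Why: PBr3 converts the electron-rich benzylic alcohol into the bromide by bromide displacement of the intermediate phosphite ester at 0 °C, conditions under which benzyl and methyl aryl ethers are stable.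

Step 7
Reactants: 8 2-(3,4,5-trimethoxyphenyl)-1,3-dithiane, 6 (5S)-5-[(1S,2R,5S)-menthyloxy]-2(5H)-furanone, 12 3-benzyloxy-4,5-dimethoxybenzyl bromide
Product: 15 (3S,4S,5S)-3-(3-benzyloxy-4,5-dimethoxybenzyl)-5-[(1S,2R,5S)-menthyloxy]-4-[2-(3,4,5-trimethoxyphenyl)-1,3-dithian-2-yl]oxolan-2-one, via lithiated dithiane 13 (not isolated), via lithium enolate 14 (not isolated)
Conditions: 8, n-BuLi, THF, −30 °C; then 6, −78 °C; then 12, DMPU, −78 → 0 °C; aq. NH4Cl
Reagents that add atoms: none
Why: n-BuLi removes the dithiane C–H to give the sulfur-stabilised carbanion 13, which adds in a Michael sense to C3 of butenolide 6 to give lithium enolate 14, and 14 is C-alkylated by bromide 12 in an SN2 step promoted by DMPU. The closest known reaction type is the tandem conjugate addition of 2-lithio-2-aryl-1,3-dithianes to 5-alkoxy-2(5H)-furanones with in-flask enolate benzylation, as used for dibenzylbutyrolactone lignans. No ring is closed; two C–C bonds (C2–C3 and C4–C7') are formed. C3 is controlled by the acetal centre C9 fixed in step 2, whose menthyloxy group blocks one face of the flat butenolide so that 13 enters anti to it; C4 is controlled by the new, very bulky aryl dithianyl group on C3, which sends the bromide to the opposite enolate face (trans). The step needs 1,4- over 1,2-addition, secured by the soft, hindered dithiane anion and the doubly activated alkoxybutenolide, and mono-C-alkylation, secured by the reactive benzylic bromide and the hindered tertiary α-carbon that results. The trans lactone relation equals the 3,4-cis relation of C9 and C7' in the oxolane, because C2 replaces C9 as ring member in step 10.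

Step 8
Reactants: 15 the dithianyl lactone from step 7
Product: 16 (3S,4S,5S)-3-(3-benzyloxy-4,5-dimethoxybenzyl)-5-[(1S,2R,5S)-menthyloxy]-4-(3,4,5-trimethoxybenzoyl)oxolan-2-one
Conditions: HgO, BF3·OEt2, THF/H2O, rt
Reagents that add atoms: water, O
Why: Thiophilic Hg(II) with BF3 ionises the C–S bonds and water captures the aryl-stabilised thionium ion (dithioacetal hydrolysis), while the lactone, acetal and benzyl ether are tolerated and C3/C4 keep the thermodynamically preferred all-trans arrangement.

Step 9
Reactants: 16 the keto lactone from step 8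
Product: 17 (2S,3S)-2-(3-benzyloxy-4,5-dimethoxybenzyl)-3-[hydroxy(3,4,5-trimethoxyphenyl)methyl]butane-1,4-diol (both epimers at the carbinol carbon)
Conditions: LiAlH4, THF, 0 °C → rt; Rochelle salt work-up; (+)-menthol recovered
Reagents that add atoms: none
Why: Hydride reduces the aryl ketone to the carbinol and opens the acyl-acetal lactone at C5, after which the released C9 hemiacetal alkoxide ejects menthoxide and the resulting aldehyde is reduced, so that C5 and C9 both end as CH2OH with C3 and C4 untouched.

Step 10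
Reactants: 17 the triol from step 9
Product: 18 [(2R,3S,4S)-4-(3-benzyloxy-4,5-dimethoxybenzyl)-2-(3,4,5-trimethoxyphenyl)oxolan-3-yl]methanol
Conditions: CSA (0.2 equiv), CH2Cl2, 0 °C → rt; Et3N quench at full conversion
Reagents that add atoms: none
Why: Acid ionises the secondary benzylic alcohol so that both epimers converge on one 3,4,5-trimethoxybenzylic cation, which the C5 hydroxyl captures in a 5-exo SN1 cycloetherification (the C9 hydroxyl could only form an oxetane); C2 is set by the C3 centre, the aryl group taking the face anti to the hydroxymethyl group, and any cis isomer can re-ionise and drain to the more stable trans isomer.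

Step 11
Reactants: 18 the benzyl-protected oxolane from step 10
Product: 19 [(2R,3S,4S)-4-(3-hydroxy-4,5-dimethoxybenzyl)-2-(3,4,5-trimethoxyphenyl)oxolan-3-yl]methanol (CNP0121704.1)
Conditions: H2 (1 atm), 10% Pd/C, EtOAc, rt
Reagents that add atoms: none
Why: Hydrogenolysis of the benzyl aryl ether on Pd/C under neutral conditions at 1 atm is much faster than cleavage of the cyclic benzylic alkyl ether C2–O1, so only the phenol should be unmasked and no stereocentre is touched.

**Compound list**

1 | furfural | O=Cc1ccco1 | starting material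
2 | furfural endoperoxide, 2,3,7-trioxabicyclo[2.2.1]hept-5-ene-1-carbaldehyde (not isolated) | O=CC12C=CC(OO1)O2 | intermediate
3 | 5-hydroxy-2(5H)-furanone (racemic) | O=C1C=CC(O)O1 | intermediate
4 | (+)-menthol, (1S,2R,5S)-2-isopropyl-5-methylcyclohexan-1-ol | C[C@H]1CC[C@@H]([C@H](C1)O)C(C)C | starting material
5 | (5R)-5-[(1S,2R,5S)-menthyloxy]-2(5H)-furanone (not isolated) | O=C1O[C@@H](O[C@H]2C[C@@H](C)CC[C@@H]2C(C)C)C=C1 | intermediate
6 | (5S)-5-[(1S,2R,5S)-menthyloxy]-2(5H)-furanone | O=C1O[C@H](O[C@H]2C[C@@H](C)CC[C@@H]2C(C)C)C=C1 | intermediate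
7 | 3,4,5-trimethoxybenzaldehyde | COc1cc(C=O)cc(OC)c1OC | starting material
8 | 2-(3,4,5-trimethoxyphenyl)-1,3-dithiane | COc1cc(C2SCCCS2)cc(OC)c1OC | intermediate
9 | 3-hydroxy-4,5-dimethoxybenzaldehyde | COc1cc(C=O)cc(O)c1OC | starting material
10 | 3-benzyloxy-4,5-dimethoxybenzaldehyde | COc1cc(C=O)cc(OCc2ccccc2)c1OC | intermediate
11 | (3-benzyloxy-4,5-dimethoxyphenyl)methanol | COc1cc(CO)cc(OCc2ccccc2)c1OC | intermediate
12 | 3-benzyloxy-4,5-dimethoxybenzyl bromide | COc1cc(CBr)cc(OCc2ccccc2)c1OC | intermediate
13 | 2-lithio-2-(3,4,5-trimethoxyphenyl)-1,3-dithiane (not isolated) | COc1cc(C2([Li])SCCCS2)cc(OC)c1OC | intermediate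
14 | lithium enolate of (4S,5S)-5-menthyloxy-4-[2-(3,4,5-trimethoxyphenyl)-1,3-dithian-2-yl]oxolan-2-one (not isolated) | [Li]OC1=C[C@H](C2(c3cc(OC)c(OC)c(OC)c3)SCCCS2)[C@@H](O[C@H]2C[C@@H](C)CC[C@@H]2C(C)C)O1 | intermediate
15 | (3S,4S,5S)-3-(3-benzyloxy-4,5-dimethoxybenzyl)-5-[(1S,2R,5S)-menthyloxy]-4-[2-(3,4,5-trimethoxyphenyl)-1,3-dithian-2-yl]oxolan-2-one | O=C1O[C@H](O[C@H]2C[C@@H](C)CC[C@@H]2C(C)C)[C@@H](C2(c3cc(OC)c(OC)c(OC)c3)SCCCS2)[C@@H]1Cc1cc(OC)c(OC)c(OCc2ccccc2)c1 | intermediate
16 | (3S,4S,5S)-3-(3-benzyloxy-4,5-dimethoxybenzyl)-5-[(1S,2R,5S)-menthyloxy]-4-(3,4,5-trimethoxybenzoyl)oxolan-2-one | O=C1O[C@H](O[C@H]2C[C@@H](C)CC[C@@H]2C(C)C)[C@@H](C(=O)c2cc(OC)c(OC)c(OC)c2)[C@@H]1Cc1cc(OC)c(OC)c(OCc2ccccc2)c1 | intermediate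
17 | (2S,3S)-2-(3-benzyloxy-4,5-dimethoxybenzyl)-3-[hydroxy(3,4,5-trimethoxyphenyl)methyl]butane-1,4-diol (carbinol epimers) | OC[C@@H](Cc1cc(OC)c(OC)c(OCc2ccccc2)c1)[C@@H](CO)C(O)c1cc(OC)c(OC)c(OC)c1 | intermediate
18 | [(2R,3S,4S)-4-(3-benzyloxy-4,5-dimethoxybenzyl)-2-(3,4,5-trimethoxyphenyl)oxolan-3-yl]methanol | COc1cc(C[C@@H]2CO[C@@H](c3cc(OC)c(OC)c(OC)c3)[C@@H]2CO)cc(OCc2ccccc2)c1OC | intermediate
19 | [(2R,3S,4S)-4-(3-hydroxy-4,5-dimethoxybenzyl)-2-(3,4,5-trimethoxyphenyl)oxolan-3-yl]methanol | COc1cc(C[C@@H]2CO[C@@H](c3cc(OC)c(OC)c(OC)c3)[C@@H]2CO)cc(O)c1OC | target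

**Step count and risks**

Total steps: 11. Longest linear sequence: 8 steps (9 → 10 → 11 → 12 → 15 → 16 → 17 → 18 → 19).

Steps most likely to fail:

Step 7. The enolate may be captured incompletely by the benzyl bromide in the one-flask sequence (proton transfer, or reversal of the conjugate addition on warming), giving mixtures of alkylated and non-alkylated lactone. The fallback separates the two bond formations. It sets out from 6 and 8: the conjugate addition is run alone and quenched with NH4Cl at −78 °C to give (4S,5S)-5-[(1S,2R,5S)-menthyloxy]-4-[2-(3,4,5-trimethoxyphenyl)-1,3-dithian-2-yl]oxolan-2-one F1, which is isolated. F1 is then deprotonated with LDA (THF, −78 °C) to regenerate enolate 14 free of other organolithium species and alkylated with 12 in the presence of DMPU, trans to the dithianyl group as before. The route is rejoined at 15.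

Step 10. Ionisation of the 3,4,5-trimethoxybenzylic alcohol may be sluggish under mild acid, and under stronger acid the cation may be intercepted by the electron-rich C7' arene (aryltetralin formation) or close with poor trans selectivity. The fallback generates the leaving group under base instead. It sets out from 17: the two primary hydroxyls are silylated selectively (TBSCl, imidazole, CH2Cl2, 0 °C) to give the 1,4-bis(tert-butyldimethylsilyl) ether of the triol F2. The remaining benzylic hydroxyl is converted at −40 °C into the benzylic methanesulfonate F3 (MsCl, Et3N, CH2Cl2), which is not isolated. TBAF in THF then frees the C5 and C9 oxygens and the C5 alkoxide closes onto C2 through the benzylic ion pair, so both epimers converge; the C9 oxygen could only form an oxetane. Without acid the oxolane cannot re-ionise towards the aryltetralin. The route is rejoined at 18.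

Step 8. Hydrolysis of the hindered dithiane may stall, or the Lewis-acidic medium may open the acyl acetal or cause epimerisation or β-elimination at C3 next to the new ketone. The fallback reduces before it hydrolyses. It sets out from 15: LiAlH4 (THF, 0 °C → rt) reduces lactone and acetal with the dithiane in place to give (2S,3S)-2-(3-benzyloxy-4,5-dimethoxybenzyl)-3-[2-(3,4,5-trimethoxyphenyl)-1,3-dithian-2-yl]butane-1,4-diol F4, with menthol released. Hg(II)-mediated hydrolysis (HgO, BF3·OEt2, aq. THF), now assisted by intramolecular capture of the thionium ion by the C5 hydroxyl, gives (2S,3S)-3-(3-benzyloxy-4,5-dimethoxybenzyl)-4-hydroxy-2-(hydroxymethyl)-1-(3,4,5-trimethoxyphenyl)butan-1-one F5, in equilibrium with its cyclic hemiketal. F5 is reduced without delay with NaBH4 (MeOH, 0 °C). The route is rejoined at 17.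

**Further compounds**

F1 | step 7 | (4S,5S)-5-[(1S,2R,5S)-menthyloxy]-4-[2-(3,4,5-trimethoxyphenyl)-1,3-dithian-2-yl]oxolan-2-one | O=C1O[C@H](O[C@H]2C[C@@H](C)CC[C@@H]2C(C)C)[C@@H](C2(c3cc(OC)c(OC)c(OC)c3)SCCCS2)C1
F2 | step 10 | 1,4-bis(tert-butyldimethylsilyl) ether of the triol | CC(C)(C)[Si](C)(C)OC[C@@H](Cc1cc(OC)c(OC)c(OCc2ccccc2)c1)[C@@H](CO[Si](C)(C)C(C)(C)C)C(O)c1cc(OC)c(OC)c(OC)c1
F3 | step 10 | benzylic methanesulfonate of the bis-silyl ether | CC(C)(C)[Si](C)(C)OC[C@@H](Cc1cc(OC)c(OC)c(OCc2ccccc2)c1)[C@@H](CO[Si](C)(C)C(C)(C)C)C(OS(C)(=O)=O)c1cc(OC)c(OC)c(OC)c1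
F4 | step 8 | (2S,3S)-2-(3-benzyloxy-4,5-dimethoxybenzyl)-3-[2-(3,4,5-trimethoxyphenyl)-1,3-dithian-2-yl]butane-1,4-diol | OC[C@@H](Cc1cc(OC)c(OC)c(OCc2ccccc2)c1)[C@@H](CO)C1(c2cc(OC)c(OC)c(OC)c2)SCCCS1
F5 | step 8 | (2S,3S)-3-(3-benzyloxy-4,5-dimethoxybenzyl)-4-hydroxy-2-(hydroxymethyl)-1-(3,4,5-trimethoxyphenyl)butan-1-one | OC[C@@H](Cc1cc(OC)c(OC)c(OCc2ccccc2)c1)[C@@H](CO)C(=O)c1cc(OC)c(OC)c(OC)c1
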